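Retrosynthesis: after the five benzyl ethers, C4–C4a and O1–C8a of the cis half (half 1, anisyl) and C4''–C4a'' and O1''–C8a'' of the trans half (half 2) are cut together. This removes both rings A as one aryne and leaves a 2,3-bis(aryl-hydroxymethyl)succinic diamide, whose C2–C3 and C2''–C3'' bonds are then cut as two aldol bonds back to a succinyl unit.
Enabling feature: C4–C3–C3''–C4'' is a succinoyl chain capped by two phloroglucinol rings A. In each chromanone, O1 and C4 sit on the adjacent ring-A carbons C8a and C4a, with the C5 oxygen next to C4a. This is the footprint of an alkoxy-polarised benzyne whose carbanion appears at C4a, at six-ring distance from C4.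
Forward: C2-symmetric succinyl bis(thiazolidinethione) → anti aldol (C2''–C3'') → syn aldol (C2–C3) → temporary cis-fused bislactone → bis(Weinreb amide) bis(silyl ether) → both rings A attached and both rings C closed in one operation → hydrogenolysis.
Stereochemistry: all four centres come from one (S)-auxiliary in the two aldol steps (anti gives trans C2''R,C3''S; syn gives cis C2S,C3S). The bislactone stores them, and no later step breaks a bond at these carbons.
Key step: step 7

Assumption: in the MgBr2·OEt2-catalysed anti aldol, the (S)-4-benzylthiazolidinethione is taken to expose the same enolate face as in the titanium-mediated Evans-syn aldol (α-carbon S, carbinol carbon R with an aryl aldehyde). Flavanone numbering (doubly primed for half 2) is used for the corresponding carbons of all intermediates, and 2 and 12 are taken as commercial.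

Step 1
Reactants: 1 succinyl chloride; 2 (S)-4-benzyl-1,3-thiazolidine-2-thione (2 equiv)
Product: 3 1,4-bis[(4S)-4-benzyl-2-thioxo-1,3-thiazolidin-3-yl]butane-1,4-dione
Conditions: Et3N, DMAP (cat.), CH2Cl2, 0 °C → rt
Reagents that add atoms: none
Why: Twofold N-acylation of the thiazolidinethione by the diacid chloride gives a C2-symmetric bis-thioimide whose two CH2 groups are homotopic, so the first aldol needs no site selection, and no stereocentre is formed.

Step 2
Reactants: 3 bis-thioimide (slight excess); 4 4-(benzyloxy)benzaldehyde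
Product: 5 (2S)-2-{(R)-[4-(benzyloxy)phenyl](trimethylsilyloxy)methyl}-1,4-bis[(4S)-4-benzyl-2-thioxo-1,3-thiazolidin-3-yl]butane-1,4-dione
Conditions: MgBr2·OEt2 (cat.), Et3N, TMSCl, EtOAc, rt
Reagents that add atoms: chlorotrimethylsilane, C[Si](C)(C)Cl
Why: Evans magnesium-halide-catalysed direct anti aldol of an N-acylthiazolidinethione: either end of 3 gives the same product, the (S)-auxiliary shields one face of the Z-enolate and sets C3'' as S, the anti topology sets C2'' as R, and silylation of the aldolate turns the catalyst over, blocks retro-aldol and γ-lactonisation and leaves a β-branched product that reacts more slowly a second time.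

Step 3
Reactants: 5 mono anti-aldol silyl ether; 6 4-methoxybenzaldehyde
Product: 9 (1S,4R,5S,8S)-4-[4-(benzyloxy)phenyl]-8-(4-methoxyphenyl)-3,7-dioxabicyclo[3.3.0]octane-2,6-dione (cis-fused; anisyl exo; benzyloxyphenyl endo), via bis-aldol adduct 7 (not isolated), via monolactone 8 (not isolated)
Conditions: TiCl4, iPr2NEt, NMP, CH2Cl2, −78 °C; 6, −78 → −20 °C; aq NH4Cl; crude in MeOH–CH2Cl2, citric acid (cat.), rt
Reagents that add atoms: none
Why: Titanium-mediated Evans-syn aldol of the remaining CH2 thioimide (chlorotitanium Z-enolate, non-chelated Zimmerman–Traxler chair kept open by NMP) sets C3 and C2 as S,S under control of the second (S)-auxiliary, and each hydroxyl, the new one at once and the other after mild desilylation, then expels the thiazolidinethione of the γ-acyl group (5-exo-trig lactonisation), which only the 3S,3''S series can do twice because the bicycle must be cis-fused.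

Step 4
Reactants: 9 bislactone
Product: 11 (2S,3S)-N1,N4-dimethoxy-N1,N4-dimethyl-2-[(S)-(4-methoxyphenyl)(trimethylsilyloxy)methyl]-3-{(R)-[4-(benzyloxy)phenyl](trimethylsilyloxy)methyl}butanediamide, via diol bis-Weinreb amide 10 (not isolated)
Conditions: MeNHOMe·HCl, iPrMgCl, THF, −20 → 0 °C; then TMSCl, imidazole (cat.), 0 °C → rt
Reagents that add atoms: N,O-dimethylhydroxylamine hydrochloride, CNOC.Cl; chlorotrimethylsilane, C[Si](C)(C)Cl
Why: Weinreb aminolysis of both γ-lactones with the magnesium amide breaks only acyl–oxygen bonds, so all four centres are retained, and silylation of the two alkoxides in the same flask prevents relactonisation.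

Step 5
Reactants: 12 3,5-bis(benzyloxy)phenol
Product: 13 3,5-bis(benzyloxy)-2-bromophenol
Conditions: NBS, CH2Cl2, −78 → 0 °C
Reagents that add atoms: N-bromosuccinimide, O=C1CCC(=O)N1Br
Why: Electrophilic aromatic bromination goes ortho to the free hydroxyl and para to a benzyloxy group, because the position between the two benzyloxy groups is the more hindered one.

Step 6
Reactants: 13 bromophenol
Product: 16 3,5-bis(benzyloxy)-2-(trimethylsilyl)phenyl trifluoromethanesulfonate, via silyl ether 14 (not isolated), via lithium phenolate 15 (not isolated)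
Conditions: HMDS, THF, 65 °C, evaporate; n-BuLi, THF, −78 °C; Tf2O, −78 → 0 °C
Reagents that add atoms: hexamethyldisilazane, C[Si](C)(C)N[Si](C)(C)C; trifluoromethanesulfonic anhydride, O=S(=O)(OS(=O)(=O)C(F)(F)F)C(F)(F)F
Why: Standard assembly of a Kobayashi aryne precursor by O-silylation, bromine–lithium exchange, retro-Brook O-to-C silyl shift and triflation of the phenolate, with the exchange at −78 °C outrunning any benzylic lithiation.

Step 7
Reactants: 11 bis(silyl ether) bis(Weinreb amide); 16 aryne precursor (2 equiv consumed, 3 equiv used)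
Product: 19 (2S,3S)-5,7-bis(benzyloxy)-3-{(2R,3S)-5,7-bis(benzyloxy)-2-[4-(benzyloxy)phenyl]-4-oxochroman-3-yl}-2-(4-methoxyphenyl)chroman-4-one, via benzyne 17 (not isolated), via ortho-potassiated aryl ether 18 (not isolated)
Conditions: KF, 18-crown-6, THF, 0 °C → rt, slow co-addition of 11 and 16; AcOH, −20 °C
Reagents that add atoms: none
Why: Proposed new method: fluoride unmasks, in the same aprotic medium, the two alkoxides of 11 and benzyne 17; each alkoxide adds to the aryne carbon remote from the flanking benzyloxy group (future C8a), the aryl carbanion thus born at C4a attacks the Weinreb carbonyl C4 five bonds away, and loss of the N-methoxy-N-methylamide gives the aryl ketone, so two C–O and two C–C bonds join three components around the succinoyl core. The closest known reaction types are the aryne annulation of salicylate esters to xanthones (O-addition, then acyl capture of the aryl anion) and the Parham cyclisation of ortho-metalated aryl ethers onto Weinreb amides to chroman-4-ones, and what is new is the aliphatic aldolate as nucleophile and the twofold use. Both rings C close in the 6-exo-trig mode, by attack of C4a on C4 and of C4a'' on C4''. No stereocentre is created: C2, C3, C3'' and C2'' keep their aldol configurations because only O–Si and acyl–N bonds are broken, so syn becomes cis and anti becomes trans. Regioselectivity rests on the inductive distortion of the aryne by the benzyloxy group next to the triple bond, which sends oxygen to C8a, puts the carbanion at C4a only and places that benzyloxy group at C5. Acyl capture must outrun protonation and retro-aldol, which is served by the absence of any O–H (silyl-masked alkoxides, THF), by the poor leaving ability of an amide enolate, and by the fact that a stray γ-lactonisation only gives a lactone that is itself an acyl acceptor for the same carbanion.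

Step 8
Reactants: 19 penta-O-benzyl biflavanone
Product: 20 (2S,3S)-3-[(2R,3S)-5,7-dihydroxy-2-(4-hydroxyphenyl)-4-oxochroman-3-yl]-5,7-dihydroxy-2-(4-methoxyphenyl)chroman-4-one
Conditions: H2 (1 atm), Pd/C, EtOAc–MeOH, rt
Reagents that add atoms: none
Why: Hydrogenolysis of the five benzyl ethers under neutral conditions frees the phenols without enolisation or opening of ring C, so the cis half is not epimerised and the methyl ether stays.

Compound list
1 | succinyl chloride | O=C(Cl)CCC(=O)Cl | starting material
2 | (S)-4-benzyl-1,3-thiazolidine-2-thione | S=C1N[C@@H](Cc2ccccc2)CS1 | starting material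
3 | 1,4-bis[(4S)-4-benzyl-2-thioxo-1,3-thiazolidin-3-yl]butane-1,4-dione | O=C(CCC(=O)N1[C@@H](Cc2ccccc2)CSC1=S)N1[C@@H](Cc2ccccc2)CSC1=S | intermediate
4 | 4-(benzyloxy)benzaldehyde | O=Cc1ccc(OCc2ccccc2)cc1 | starting material
5 | mono anti-aldol silyl ether (C3'' S, C2'' R) | O=C(C[C@@H]([C@@H](O[Si](C)(C)C)c1ccc(OCc2ccccc2)cc1)C(=O)N1[C@@H](Cc2ccccc2)CSC1=S)N1[C@@H](Cc2ccccc2)CSC1=S | intermediate
6 | 4-methoxybenzaldehyde | COc1ccc(C=O)cc1 | starting material
7 | bis-aldol adduct, free C2 hydroxyl (C2 S, C3 S, C3'' S, C2'' R) | O=C([C@H]([C@H](O)c1ccc(OC)cc1)[C@@H]([C@@H](O[Si](C)(C)C)c1ccc(OCc2ccccc2)cc1)C(=O)N1[C@@H](Cc2ccccc2)CSC1=S)N1[C@@H](Cc2ccccc2)CSC1=S | intermediate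
8 | monolactone (C2–O acylated by C4''), thioimide at C4, silyl ether at C2'' | O=C1O[C@H](c2ccc(OC)cc2)[C@@H](C(=O)N2[C@@H](Cc3ccccc3)CSC2=S)[C@H]1[C@@H](O[Si](C)(C)C)c1ccc(OCc2ccccc2)cc1 | intermediate
9 | (1S,4R,5S,8S)-4-[4-(benzyloxy)phenyl]-8-(4-methoxyphenyl)-3,7-dioxabicyclo[3.3.0]octane-2,6-dione | O=C1O[C@@H](c2ccc(OCc3ccccc3)cc2)[C@H]2C(=O)O[C@H](c3ccc(OC)cc3)[C@@H]12 | intermediate
10 | diol bis-Weinreb amide (present in the flask as its bis(chloromagnesium) alkoxide) | CON(C)C(=O)[C@H]([C@H](O)c1ccc(OC)cc1)[C@@H]([C@@H](O)c1ccc(OCc2ccccc2)cc1)C(=O)N(C)OC | intermediate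
11 | bis(trimethylsilyl ether) bis-Weinreb amide | CON(C)C(=O)[C@H]([C@H](O[Si](C)(C)C)c1ccc(OC)cc1)[C@@H]([C@@H](O[Si](C)(C)C)c1ccc(OCc2ccccc2)cc1)C(=O)N(C)OC | intermediate
12 | 3,5-bis(benzyloxy)phenol | Oc1cc(OCc2ccccc2)cc(OCc2ccccc2)c1 | starting material
13 | 3,5-bis(benzyloxy)-2-bromophenol | Oc1cc(OCc2ccccc2)cc(OCc2ccccc2)c1Br | intermediate
14 | [3,5-bis(benzyloxy)-2-bromophenoxy]trimethylsilane | C[Si](C)(C)Oc1cc(OCc2ccccc2)cc(OCc2ccccc2)c1Br | intermediate
15 | lithium 3,5-bis(benzyloxy)-2-(trimethylsilyl)phenolate | [Li+].[O-]c1cc(OCc2ccccc2)cc(OCc2ccccc2)c1[Si](C)(C)C | intermediate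
16 | 3,5-bis(benzyloxy)-2-(trimethylsilyl)phenyl trifluoromethanesulfonate | C[Si](C)(C)c1c(OS(=O)(=O)C(F)(F)F)cc(OCc2ccccc2)cc1OCc1ccccc1 | intermediate
17 | 3,5-bis(benzyloxy)-1,2-didehydrobenzene | C1#CC(OCc2ccccc2)=CC(OCc2ccccc2)=C1 | intermediate
18 | C4a-potassiated aryl ether of half 1, drawn with half 2 already closed (the order of the two closures is immaterial) | CON(C)C(=O)[C@H]([C@H](Oc1cc(OCc2ccccc2)cc(OCc2ccccc2)c1[K])c1ccc(OC)cc1)[C@@H]1C(=O)c2c(OCc3ccccc3)cc(OCc3ccccc3)cc2O[C@H]1c1ccc(OCc2ccccc2)cc1 | intermediate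
19 | penta-O-benzyl biflavanone (2S,3S,2''R,3''S) | COc1ccc([C@H]2Oc3cc(OCc4ccccc4)cc(OCc4ccccc4)c3C(=O)[C@H]2[C@@H]2C(=O)c3c(OCc4ccccc4)cc(OCc4ccccc4)cc3O[C@H]2c2ccc(OCc3ccccc3)cc2)cc1 | intermediate
20 | (2S,3S)-3-[(2R,3S)-5,7-dihydroxy-2-(4-hydroxyphenyl)-4-oxochroman-3-yl]-5,7-dihydroxy-2-(4-methoxyphenyl)chroman-4-one | COc1ccc([C@H]2Oc3cc(O)cc(O)c3C(=O)[C@H]2[C@@H]2C(=O)c3c(O)cc(O)cc3O[C@H]2c2ccc(O)cc2)cc1 | target

Total step count: 8. Longest linear sequence: 6 (steps 1, 2, 3, 4, 7, 8).

Steps most likely to fail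

Step 7. What may go wrong:
- protonation of the C4a carbanion before acyl capture;
- retro-aldol cleavage of the unmasked aldolates;
- base-induced epimerisation and ring opening of the cis half once its ketone is free.

The fallback uses known chemistry, sets out from 9 and comes back at 19. Step 4 is quenched with aqueous NH4Cl instead of TMSCl, and diol 10 is isolated. Aryne O–H insertion of the neutral hydroxyls (16, CsF, MeCN, rt; the oxonium proton quenches the carbanion) gives the bis(3,5-dibenzyloxyphenyl ether) bis-Weinreb amide F1. Reduction with i-Bu2AlH (THF, −78 °C) gives the dialdehyde F2. Pinnick oxidation (NaClO2, NaH2PO4, 2-methyl-2-butene, t-BuOH–H2O) gives the diacid F3. Twofold intramolecular Friedel–Crafts acylation through the mixed trifluoroacetic anhydride (TFAA, CH2Cl2, 0 °C) is the classical closure of 3-aryloxypropanoic acids to chroman-4-ones. It forms the same C4–C4a and C4''–C4a'' bonds and delivers 19.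

Step 3. What may go wrong:
- loss of the benzylic silyl ether under TiCl4, with premature lactonisation onto the acyl group that is to be enolised;
- erosion of facial selectivity by the neighbouring stereocentre.

The fallback sets out from 5 and comes back at 9. The unbranched thioimide of 5 is the less hindered acyl donor. It is transacylated with (S)-4-benzyl-1,3-oxazolidin-2-one deprotonated by n-BuLi (THF, −78 °C) to the mixed imide F4. The boron-mediated Evans syn aldol (Bu2BOTf, Et3N, CH2Cl2, −78 → 0 °C, then 6; non-oxidative work-up with MeOH) tolerates silyl ethers and gives the syn adduct F5 with the same C2 S, C3 S sense. Citric acid in MeOH then removes the silyl group, and both hydroxyls lactonise with loss of the two auxiliaries to 9.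

Step 2. What may go wrong:
- a second aldol at the other end;
- O-acylation of the enolate by the second activated acyl group;
- insufficient anti or facial selectivity.

The fallback sets out from 2 and comes back at 5. Compound 2 is acylated with commercial 4-tert-butoxy-4-oxobutanoic acid (DCC, DMAP, CH2Cl2) to the thioimide ester F6, in which only one end can be enolised softly. The same MgBr2·OEt2-catalysed anti aldol with 4 gives the silyl ether F7. TMSOTf with 2,6-lutidine (CH2Cl2, 0 °C, then pH 6 buffer) cleaves the tert-butyl ester while the silyl ether stays, giving the acid F8. DCC/DMAP coupling with a second equivalent of 2 gives 5.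

Further compounds
F1 | step 7 | (2S,3S)-2-{(S)-[3,5-bis(benzyloxy)phenoxy](4-methoxyphenyl)methyl}-3-{(R)-[3,5-bis(benzyloxy)phenoxy][4-(benzyloxy)phenyl]methyl}-N1,N4-dimethoxy-N1,N4-dimethylbutanediamide | CON(C)C(=O)[C@H]([C@H](Oc1cc(OCc2ccccc2)cc(OCc2ccccc2)c1)c1ccc(OC)cc1)[C@@H]([C@@H](Oc1cc(OCc2ccccc2)cc(OCc2ccccc2)c1)c1ccc(OCc2ccccc2)cc1)C(=O)N(C)OC
F2 | step 7 | corresponding (2S,3S)-butanedial | O=C[C@H]([C@H](Oc1cc(OCc2ccccc2)cc(OCc2ccccc2)c1)c1ccc(OC)cc1)[C@@H]([C@@H](Oc1cc(OCc2ccccc2)cc(OCc2ccccc2)c1)c1ccc(OCc2ccccc2)cc1)C=O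
F3 | step 7 | corresponding (2S,3S)-butanedioic acid | OC(=O)[C@H]([C@H](Oc1cc(OCc2ccccc2)cc(OCc2ccccc2)c1)c1ccc(OC)cc1)[C@@H]([C@@H](Oc1cc(OCc2ccccc2)cc(OCc2ccccc2)c1)c1ccc(OCc2ccccc2)cc1)C(=O)O
F4 | step 3 | mixed imide: 5 with the unbranched thioimide replaced by (S)-4-benzyl-2-oxo-1,3-oxazolidin-3-yl | O=C(C[C@@H]([C@@H](O[Si](C)(C)C)c1ccc(OCc2ccccc2)cc1)C(=O)N1[C@@H](Cc2ccccc2)CSC1=S)N1[C@@H](Cc2ccccc2)COC1=O
F5 | step 3 | boron syn-aldol adduct of F4 with 6 (C2 S, C3 S, C3'' S, C2'' R) | O=C([C@H]([C@H](O)c1ccc(OC)cc1)[C@@H]([C@@H](O[Si](C)(C)C)c1ccc(OCc2ccccc2)cc1)C(=O)N1[C@@H](Cc2ccccc2)CSC1=S)N1[C@@H](Cc2ccccc2)COC1=O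
F6 | step 2 | tert-butyl 4-[(4S)-4-benzyl-2-thioxo-1,3-thiazolidin-3-yl]-4-oxobutanoate | CC(C)(C)OC(=O)CCC(=O)N1[C@@H](Cc2ccccc2)CSC1=S
F7 | step 2 | anti-aldol silyl ether of F6 with 4 (C3'' S, C2'' R) | CC(C)(C)OC(=O)C[C@@H]([C@@H](O[Si](C)(C)C)c1ccc(OCc2ccccc2)cc1)C(=O)N1[C@@H](Cc2ccccc2)CSC1=S
F8 | step 2 | carboxylic acid from F7 | OC(=O)C[C@@H]([C@@H](O[Si](C)(C)C)c1ccc(OCc2ccccc2)cc1)C(=O)N1[C@@H](Cc2ccccc2)CSC1=S
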